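Your product, monomer in chains, is one entry in a ledger kept on free monomer, the limiting reagent.

| setting | alpha | delta | gamma | flask |
|---|---|---|---|---|
| free monomer | 0.20 M | 0.45 M | 0.30 M | 0.30 M |
| pre-initiator | 2.8 mM | 2.8 mM | 4.2 mM | 2.8 mM |
| remark | run made earlier | run made earlier | run made earlier |  |
| time |  |  |  | 3.0 h |

- alpha (time / min: monomer in chains / %, free monomer / %): 15.0: 0.2, 99.3; 30.0: 3.0, 96.5; 50.0: 13.2, 87.7; 60.0: 21.2, 80.0; 80.0: 36.8, 63.5; 90.0: 45.6, 54.2; 120: 68.2, 31.7
- delta (time / min: monomer in chains / %, free monomer / %): 15.0: 0.1, 98.8; 30.0: 6.3, 93.6; 50.0: 23.6, 77.6; 60.0: 33.7, 66.3; 80.0: 54.4, 44.7; 90.0: 63.7, 36.1; 120: 80.9, 18.9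
- gamma (time / min: monomer in chains / %, free monomer / %): 10.0: 0.2, 99.5; 25.0: 4.4, 96.2; 50.0: 24.8, 76.4; 80.0: 57.0, 41.7; 120: 85.0, 15.7

(standard deviation of a reading: 0.5 percentage points)

- the average divides the monomer in chains by the number of chains begun, living and dead together
- what may be going on: free monomer + initiator -> living end + monomer in chains; free monomer + living end -> monomer in chains + living end; pre-initiator -> initiator; initiator + monomer in chains -> spent initiator
- the earlier runs do not show the number of chains; that part of a forecast is a guess

- average number of monomer units in a chain (chains begun, living or dead) at 3.0 h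
- part of the free monomer that has reacted at 3.0 h

At 120 min the alpha run books 31.7% free and 68.2% in chains, and the delta run 18.9% and 80.9%, so these two entries close the books within the scatter of 0.5 percentage points. Spent initiator is the third entry. Each one takes one unit of monomer in chains and comes from one pre-initiator, so in this flask it holds at most 0.933% of the charge.

For the free entry I replace the curve by a mean slope of ln[free monomer], a pseudo-first-order constant. From 90.0 min to 120 min it is 0.0179 min⁻¹ in alpha and 0.0216 min⁻¹ in delta. With 0.400 as the fraction of the way from alpha's charge to delta's, my estimate for the flask is 0.0194 min⁻¹. Interpolating the last readings the same way and holding that slope to 3.0 h leaves 8.07% free. Alpha's slope was still rising, from 0.0115 min⁻¹ between 60.0 min and 80.0 min to 0.0179 min⁻¹, so I expect this entry to err high.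

The readings do not show the chains, but each chain begun takes one pre-initiator. My estimate of the monomer reacted in the flask, divided by the pre-initiator charged, therefore gives 98.5, the floor length, and the flask's average should stand at or above it.

The forecast says 92.7% reacted, which leaves 7.30% free, less than my 8.07%, and 180 units, on this ground for the units: “I guess about 55% efficiency”.

The flask gives 93.7% reacted and 811 units.

    free monomer + initiator → living end + monomer in chains (k = 4.90 × 10⁻⁴ M⁻¹ s⁻¹)
    free monomer + living end → monomer in chains + living end, rate k2*[living end]*[free monomer] (k = 1.10 M⁻¹ s⁻¹)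
    pre-initiator → initiator (k = 1.20 × 10⁻⁴ s⁻¹)
    initiator + monomer in chains → spent initiator (k = 0.00300 M⁻¹ s⁻¹)

The flask's average stands 8.24 times the floor length, the forecast's 1.83 times. In the flask at 3.00 h, the 2.8 mM of pre-initiator charged stands as 0.766 mM pre-initiator, 0.138 mM initiator, 0.345 mM living end and 1.55 mM spent initiator. Read the same flask at 80 min: 46.2% has reacted, so the floor length is 49.5, and the average is 517, which is 10.4 times that floor, with 56% of the pre-initiator still unconverted.

All runs were computed on assumed constants, and the scatter is random.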